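## Structural features

- The target 31 is an 18-membered bis(bibenzyl) macrocycle built from four six-membered rings: a 2-methoxy-1,4-benzoquinone (ring A), a para-phenylene (ring B), a 1,2,4-trisubstituted phenol ring (ring C) and a meta-phenylene (ring D).
- The rings are joined in the order A–CH2CH2–B–O–C–CH2CH2–D–O–A. Ring A atoms are written a1 to a6 here: a1 carries OMe, a2 is CH, a3 and a6 are the carbonyl carbons, a4 carries the ring D oxygen and the neighbouring a5 carries the ethylene bridge to ring B.
- On ring C the free hydroxyl is ortho to the ring B oxygen and para to the ethylene bridge to ring D.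
- There is no stereocentre and no stereogenic double bond, so the problems are regiochemical and entropic.
- The fragile groups are the quinone (sensitive to base, nucleophiles and reductants, with a vinylogous ester at a1) and the catechol-type phenol of ring C.
- The real difficulty is twofold: closing an 18-membered ring that contains a rigid para-phenylene, and preparing a pentasubstituted ring A whose four oxygens all have different roles.
- The key step uses the fact that ring B has only two substituents, oxygen on b1 and carbon on b4, in a para relationship. This is the pattern of a [4+2] adduct between a 2-aryloxybuta-1,3-diene on the ring C oxygen and an ethynyl ketone on the ring A side chain. Ring B can therefore be created in the ring-closing event by forming bonds b2–b3 and b4–b5, and the carbonyl next to b4, being para to the aryloxy group, can be reduced to CH2 at the end.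

## Logic of the disconnections

**31 to 30.** The two quinone C=O bonds are traced back to the para-hydroquinone. The quinone is the most fragile group, so it is made last. The forward step needs an oxidant that takes the hydroquinone and spares the ring C phenol.

**30 to 29.** Three O–benzyl bonds and a carbonyl on the carbon attached to b4 are restored. One hydrogenolysis removes all four, so the protecting groups cost no separate step. The demand is complete reduction of the aryl ketone to CH2, not only to the alcohol.

**29 to 28.** Ring B is taken back to the cyclohexa-1,4-diene level. This costs one dehydrogenation and lets the macrocycle close onto a bent, non-aromatic ring.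

**28 to 27.** Bonds b2–b3 and b4–b5 are cut, which opens ring B and the macrocycle together. The result is an open-chain compound with a dienyl ether on ring C and an ynone on ring A. The forward cycloaddition must give para, not meta, bridging and must beat oligomerisation. The structures of 27 and 28 were recounted against 31: the ring has 18 members through b1 and b4 and the oxygen patterns of rings A and C agree. The skeleton and the benzyl protection are therefore kept, and only the order of installing diene and ynone is redesigned.

**27 to 26 to 24 to 23.** The carbonyl–alkynyl C–C bond is cut (addition of 25 to an aldehyde), and the aldehyde is traced to a primary alcohol. A carbonyl group or an alkyne would not survive titanium methylenation or hydroboration, so both are introduced after those steps. An amide precursor of the ynone is avoided for the same reason, and because the liberated amine adds to terminal ynones. The three forward steps must spare the dienyl ether.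

**23 to 14 + 21.** The aryl–CH2 bond between ring C and the C–D bridge is cut (B-alkyl Suzuki–Miyaura coupling). This gives two fragments of similar size and makes the bibenzyl without an alkene reduction that would endanger benzyl ethers. The demand is that no B–H remains when 21 is added and that the palladium step runs at low temperature.

**21 to 20 to 18 + 19, and 18 to 16 to 15.** The enol ether C=CH2 is traced to an ester carbonyl and the ester to a phenol. The diene is built on a small aryl bromide that has no other carbonyl group. The phenol oxygen comes from a formyl group by aryl migration, so the 1,2,4-pattern of ring C is bought with the starting material.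

**14 to 12 + 13, and 12 to 10.** The aryl–vinyl bond on ring D is cut, and the hydroxyethyl chain is traced to an allyl group by removing one carbon. The alkene cleavage has to come before the vinyl group is introduced, so that only one alkene is present when one is cleaved.

**10 to 8 + 9.** The O–aryl bond between the a4 oxygen and ring D is cut (Ullmann coupling). The forward step must couple a hindered 2,6-disubstituted phenol and must choose C–I over C–Br.

**8 to 7 to 5 + 6.** The a5–CH2 bond is cut by a retro-Claisen step to an O-allyl ether on the a4 oxygen. The oxygen that later becomes the diaryl ether delivers the carbon chain to its only free ortho position, so the contiguous a4/a5 substitution is regiospecific.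

**5 to 3 to 2 to 1.** The a4 oxygen is traced to a formyl group (aryl migration) and the formyl group to a C–H para to OMe. Two benzyl ethers mask the future quinone oxygens. The forward formylation must go para to OMe.

## Other disconnections considered

**Alternative 1:** The cut is inside ring A, at the a6–a1 bond. In the forward direction the macrocyclic 4-hydroxy-4-(methoxyethynyl)cyclobutenone A2 is heated. A four-electron ring opening gives an enynyl ketene, which closes between the ketene carbon and the methoxy-bearing alkyne carbon. After hydrogen transfer this gives the quinone A1, the silyl ether of 31, and one desilylation finishes the synthesis.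

- In its favour: the order of substituents on ring A is fixed by the order of additions to a four-membered ring, no hydroquinone protection or final oxidation is needed, and only one step follows the key step. On ring A regiocontrol and on length of the endgame this plan is better than the chosen one.
- Against it: the 18-membered ring must already be closed around the cyclobutenone, so the macrocyclisation is moved and not solved. The step builds one ring and one skeletal bond, where the chosen step builds two of each. The aryloxy group on the cyclobutenedione precursor of A2 is a leaving group towards the alkynyl anion, and the ketene can also close to five-membered products.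
- Comparison: both key steps are reagent-free thermal pericyclic reactions, so they are equal in mechanism type. Alternative 1 saves the five-step oxygenation and Claisen sequence on ring A but needs its own macrocyclisation and four-membered-ring chemistry, so the total length is expected to be comparable.

**Alternative 2:** The cut is the O–a4 bond. In the forward direction the ring D phenoxide of the seco bromoquinone A4 attacks the bromine-bearing carbon a4 under mild carbonate base at high dilution. Loss of bromide gives A3, the methoxymethyl ether of 31, and acid removes the acetal.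

- In its favour: ring B comes from a purchased para-substituted arene, the quinone is already at its final oxidation level, and the position of bromine fixes the regiochemistry. Phenoxide substitution on haloquinones is well established between separate molecules. On precedent for the key step and on the length of the endgame this plan is better than the chosen one. It also avoids an Ullmann coupling of a hindered phenol.
- Against it: a quinone has to survive phenoxide and base for the long reaction time that dilution imposes. Electron transfer from the phenoxide, attack at the methoxy-bearing a1 or at unsubstituted a2, and base-induced tautomerisation of the alkylquinone are all open. The bromoquinone has to be generated late in a molecule that carries a free phenol.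
- Comparison: the chosen plan closes the ring under neutral thermal conditions with ring A masked, but its key step is untested. Alternative 2 forms one ring in its key step and the chosen plan two. Step counts should be similar or slightly lower for alternative 2.

**Alternative 3:** The cut is the bond between the ring B oxygen and ring C. In the forward direction the 2,6-dibromo-4-alkylphenolate of the seco bisphenol A6 is oxidised at an anode. The ring B phenol oxygen adds to a bromine-bearing ortho carbon, and zinc reduction of the bromodienone gives the ortho-hydroxy diaryl ether A5 with one residual bromine.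

- In its favour: both coupling partners are simple phenols, ring B is purchased, and the ortho bromines block C–C coupling and leave exactly the hydroxyl/aryloxy pattern of ring C. Ring A is carried as the same dibenzyl hydroquinone ether as in the chosen plan, and the residual bromine should fall in the same hydrogenolysis as the benzyl groups. The endgame is therefore two steps, one fewer than the chosen plan, and the building blocks are cheaper.
- Against it: the tetraoxygenated ring A is itself easily oxidised and may compete at the electrode. Coupling between molecules gives oligomers, addition at the alkyl-bearing para carbon is possible, and the approach of the ring B oxygen to the ortho carbon is constrained inside a forming macrocycle.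
- Comparison: the two plans are equal in the protection of ring A and in the final oxidation. The anodic plan reaches its seco compound in fewer steps. Its selectivity rests on electrode potential and conformation, whereas the chosen step has an orbital-controlled regiochemical preference and forms two C–C bonds.

Key step: step 17

Remark on the chemistry: the only stereocentre on the way (alcohol 26) is formed as a racemate and removed in step 16. Ring B atoms are b1 (oxygen-bearing), b2 (diene CH2 next to b1), b3 (alkyne CH), b4 (acyl-bearing), b5 (vinyl CH2 terminus) and b6 (diene CH).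

## Route

Step 1
Reactants: 1 2-methoxyhydroquinone
Product: 2 1,4-bis(benzyloxy)-2-methoxybenzene
Conditions: BnBr (2.3 equiv), K2CO3, DMF, 60 °C, N2
Reagents that add atoms: benzyl bromide, BrCc1ccccc1
Why: Double Williamson etherification of both phenoxides; exclusion of air prevents oxidation of the hydroquinone to the quinone before alkylation.

Step 2
Reactants: 2 1,4-bis(benzyloxy)-2-methoxybenzene
Product: 3 2,5-bis(benzyloxy)-4-methoxybenzaldehyde
Conditions: POCl3, DMF, 0 → 70 °C; then aq NaOAc
Reagents that add atoms: N,N-dimethylformamide, CN(C)C=O; water, O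
Why: Vilsmeier–Haack formylation of a 1,2,4-trialkoxybenzene goes to the position para to OMe and ortho to OBn, the future a4; the position between OMe and OBn is shielded.

Step 3
Reactants: 3 2,5-bis(benzyloxy)-4-methoxybenzaldehyde
Product: 5 2,5-bis(benzyloxy)-4-methoxyphenol, via aryl formate 4 (not isolated)
Conditions: mCPBA, CH2Cl2, 0 °C → rt; then K2CO3, MeOH, rt, N2
Reagents that add atoms: 3-chloroperbenzoic acid, OOC(=O)c1cccc(Cl)c1
Why: Baeyer–Villiger oxidation in which the electron-rich aryl group migrates in preference to hydrogen; methanolysis of the formate frees the a4 phenol.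

Step 4
Reactants: 5 2,5-bis(benzyloxy)-4-methoxyphenol; 6 allyl bromide
Product: 7 1,4-bis(benzyloxy)-2-methoxy-5-(prop-2-en-1-yloxy)benzene
Conditions: K2CO3, acetone, reflux
Reagents that add atoms: none
Why: Williamson O-allylation of the phenoxide.

Step 5
Reactants: 7 1,4-bis(benzyloxy)-2-methoxy-5-(prop-2-en-1-yloxy)benzene
Product: 8 3,6-bis(benzyloxy)-4-methoxy-2-(prop-2-en-1-yl)phenol
Conditions: N,N-diethylaniline, 190 °C, Ar
Reagents that add atoms: none
Why: Aromatic Claisen rearrangement ([3,3] shift, then tautomerisation); one ortho position carries OBn and the para position carries OMe, so the allyl group can only arrive at a5.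

Step 6
Reactants: 8 3,6-bis(benzyloxy)-4-methoxy-2-(prop-2-en-1-yl)phenol; 9 1-bromo-3-iodobenzene
Product: 10 1,4-bis(benzyloxy)-2-(3-bromophenoxy)-5-methoxy-3-(prop-2-en-1-yl)benzene
Conditions: CuI (10 mol %), picolinic acid (20 mol %), K3PO4, DMSO, 85 °C; 9 (1.5 equiv)
Reagents that add atoms: none
Why: Ullmann diaryl ether coupling under ligand conditions suited to 2,6-disubstituted phenols; the C–I bond reacts well before the C–Br bond, which is kept for step 8.

Step 7
Reactants: 10 1,4-bis(benzyloxy)-2-(3-bromophenoxy)-5-methoxy-3-(prop-2-en-1-yl)benzene
Product: 12 2-[2,5-bis(benzyloxy)-6-(3-bromophenoxy)-3-methoxyphenyl]ethan-1-ol, via arylacetaldehyde 11 (not isolated)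
Conditions: OsO4 (2 mol %), NaIO4, 2,6-lutidine, dioxane–H2O, rt; extractive work-up; then NaBH4, MeOH, 0 °C
Reagents that add atoms: osmium tetroxide, O=[Os](=O)(=O)=O; sodium periodate, [Na+].[O-]I(=O)(=O)=O
Why: Lemieux–Johnson cleavage of the only alkene removes the terminal carbon; immediate borohydride reduction stores the enolisable arylacetaldehyde as a primary alcohol that is inert in steps 8 and 13.

Step 8
Reactants: 12 2-[2,5-bis(benzyloxy)-6-(3-bromophenoxy)-3-methoxyphenyl]ethan-1-ol; 13 potassium vinyltrifluoroborate (CH2=CHBF3K)
Product: 14 2-[2,5-bis(benzyloxy)-6-(3-ethenylphenoxy)-3-methoxyphenyl]ethan-1-ol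
Conditions: Pd(dppf)Cl2 (3 mol %), Cs2CO3, THF–H2O (9:1), 80 °C
Reagents that add atoms: none
Why: Suzuki–Miyaura vinylation of the aryl bromide; it follows step 7 so that the molecule never holds two alkenes when one has to be cleaved.

Step 9
Reactants: 15 5-bromo-2-hydroxybenzaldehyde
Product: 16 2-(benzyloxy)-5-bromobenzaldehyde
Conditions: BnBr, K2CO3, DMF, rt
Reagents that add atoms: benzyl bromide, BrCc1ccccc1
Why: Williamson etherification; the bromine para to this oxygen fixes the ring C pattern from the outset.

Step 10
Reactants: 16 2-(benzyloxy)-5-bromobenzaldehyde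
Product: 18 2-(benzyloxy)-5-bromophenol, via aryl formate 17 (not isolated)
Conditions: mCPBA, CH2Cl2, rt; then K2CO3, MeOH, rt
Reagents that add atoms: 3-chloroperbenzoic acid, OOC(=O)c1cccc(Cl)c1
Why: Baeyer–Villiger oxidation of an ortho-alkoxybenzaldehyde with aryl migration, then methanolysis; the new hydroxyl is meta to bromine and ortho to OBn, as ring C requires.

Step 11
Reactants: 18 2-(benzyloxy)-5-bromophenol; 19 acryloyl chloride
Product: 20 2-(benzyloxy)-5-bromophenyl prop-2-enoate
Conditions: Et3N, CH2Cl2, 0 °C, BHT (trace)
Reagents that add atoms: none
Why: O-acylation of the phenol by an acid chloride.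

Step 12
Reactants: 20 2-(benzyloxy)-5-bromophenyl prop-2-enoate
Product: 21 1-(benzyloxy)-4-bromo-2-(buta-1,3-dien-2-yloxy)benzene
Conditions: Cp2TiMe2 (2.5 equiv), toluene–THF, 65 °C, dark, Ar; filtration through basic alumina
Reagents that add atoms: dimethyltitanocene (Cp2TiMe2), C[Ti](C)(C1C=CC=C1)C1C=CC=C1
Why: Petasis methylenation of the ester carbonyl through Cp2Ti=CH2 and an oxatitanacyclobutane converts the acrylate into the 2-aryloxybuta-1,3-diene; on this small fragment no other carbonyl group or alkyne meets the titanium carbene.

Step 13
Reactants: 14 2-[2,5-bis(benzyloxy)-6-(3-ethenylphenoxy)-3-methoxyphenyl]ethan-1-ol; 21 1-(benzyloxy)-4-bromo-2-(buta-1,3-dien-2-yloxy)benzene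
Product: 23 2-[2,5-bis(benzyloxy)-6-(3-{2-[4-(benzyloxy)-3-(buta-1,3-dien-2-yloxy)phenyl]ethyl}phenoxy)-3-methoxyphenyl]ethan-1-ol, via B-alkyl-9-BBN borane 22 (not isolated)
Conditions: 14, 9-BBN (2.2 equiv), THF, 0 °C → rt; then 3 M aq K3PO4, 15 min; then 21 (1.2 equiv), Pd(OAc)2 (5 mol %), SPhos (10 mol %), THF, 40 °C
Reagents that add atoms: none
Why: Anti-Markovnikov hydroboration of the styrene and B-alkyl Suzuki–Miyaura coupling with the aryl bromide build the C–D ethylene bridge without a stilbene reduction, so benzyl ethers and diene are untouched. One equivalent of borane is consumed by the hydroxyl, and residual B–H is destroyed by the aqueous base before the diene is added.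

Step 14
Reactants: 23 2-[2,5-bis(benzyloxy)-6-(3-{2-[4-(benzyloxy)-3-(buta-1,3-dien-2-yloxy)phenyl]ethyl}phenoxy)-3-methoxyphenyl]ethan-1-ol
Product: 24 2-[2,5-bis(benzyloxy)-6-(3-{2-[4-(benzyloxy)-3-(buta-1,3-dien-2-yloxy)phenyl]ethyl}phenoxy)-3-methoxyphenyl]acetaldehyde
Conditions: Dess–Martin periodinane, NaHCO3, CH2Cl2, 0 °C → rt; used at once
Reagents that add atoms: none
Why: Buffered Dess–Martin oxidation of the primary alcohol stops at the aldehyde and should leave the acid-sensitive enol ether diene intact.

Step 15
Reactants: 24 2-[2,5-bis(benzyloxy)-6-(3-{2-[4-(benzyloxy)-3-(buta-1,3-dien-2-yloxy)phenyl]ethyl}phenoxy)-3-methoxyphenyl]acetaldehyde; 25 ethynylmagnesium bromide (HC≡CMgBr)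
Product: 26 racemic 1-[2,5-bis(benzyloxy)-6-(3-{2-[4-(benzyloxy)-3-(buta-1,3-dien-2-yloxy)phenyl]ethyl}phenoxy)-3-methoxyphenyl]but-3-yn-2-ol
Conditions: HC≡CMgBr (3 equiv), THF, −78 → 0 °C; aq NH4Cl
Reagents that add atoms: none
Why: 1,2-Addition of the alkynyl Grignard reagent to the aldehyde; the carbinol centre is formed as a racemate and needs no control because step 16 removes it.

Step 16
Reactants: 26 racemic 1-[2,5-bis(benzyloxy)-6-(3-{2-[4-(benzyloxy)-3-(buta-1,3-dien-2-yloxy)phenyl]ethyl}phenoxy)-3-methoxyphenyl]but-3-yn-2-ol
Product: 27 1-[2,5-bis(benzyloxy)-6-(3-{2-[4-(benzyloxy)-3-(buta-1,3-dien-2-yloxy)phenyl]ethyl}phenoxy)-3-methoxyphenyl]but-3-yn-2-one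
Conditions: Dess–Martin periodinane, NaHCO3, CH2Cl2, 0 °C; kept cold and dilute
Reagents that add atoms: none
Why: Oxidation of the secondary propargylic alcohol to the terminal ynone under neutral conditions; no amide precursor is used, so no liberated amine can add to the ynone.

Step 17
Reactants: 27 1-[2,5-bis(benzyloxy)-6-(3-{2-[4-(benzyloxy)-3-(buta-1,3-dien-2-yloxy)phenyl]ethyl}phenoxy)-3-methoxyphenyl]but-3-yn-2-one
Product: 28 macrocyclic cyclohexa-1,4-dienyl ketone (ring B at the dihydro level; rings A and C as benzyl ethers)
Conditions: toluene, 100 °C, BHT, base-washed glassware, Ar; syringe-pump addition over 12 h to ≤ 1 mM, then 12 h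
Reagents that add atoms: none
Why: Proposed new method: the closest known reaction types are the thermal normal-demand [4+2] cycloaddition of 2-alkoxy- or 2-aryloxybuta-1,3-dienes with ethynyl ketones, which gives 1-acyl-4-oxycyclohexa-1,4-dienes, and macrocyclising intramolecular Diels–Alder reactions; forming a para-phenylene precursor and an 18-membered diaryl ether ring in one event is untested. The concerted, asynchronous cycloaddition joins the CH2 terminus next to the oxygen-bearing diene carbon (largest HOMO coefficient) to the terminal β carbon of the ynone (largest LUMO coefficient) and the vinyl terminus to the α carbon, so the new bonds are b2–b3 and b4–b5. Ring B closes as a six-membered cyclohexa-1,4-diene in the suprafacial [4+2] mode, and the 18-membered ring closes in the same event because the diene is tethered through the oxygen on its 2-position and the dienophile through its acyl group (a type 2 intramolecular arrangement bridging b1 and b4). No stereocentre is formed. The step needs para over meta bridging and ring closure over oligomerisation: the first rests on the matched polarisation of donor diene and acceptor alkyne, which a flexible 14-atom tether should not override, and the second on slow addition that keeps 27 near 1 mM. The ring that closes is a bent, non-aromatic diene, so less strain is paid than in a closure between two finished arenes. BHT and base-washed glassware protect the enol ether and the ynone from radical and acid pathways.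

Step 18
Reactants: 28 macrocyclic cyclohexa-1,4-dienyl ketone
Product: 29 macrocyclic aryl ketone (ring B aromatic; tribenzyl ether)
Conditions: DDQ (1.1 equiv), benzene, rt
Reagents that add atoms: none
Why: Dehydrogenation of the cyclohexa-1,4-diene by hydride abstraction and proton loss gives the arene; aromatisation should be much faster than oxidative attack on benzyl ethers.

Step 19
Reactants: 29 macrocyclic aryl ketone
Product: 30 macrocyclic 2-methoxyhydroquinone with free ring C phenol
Conditions: H2 (4 bar), 10% Pd/C (zerovalent palladium on carbon), EtOAc–AcOH, HClO4 (cat.), rt; handled under Ar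
Reagents that add atoms: none
Why: Catalytic hydrogenolysis cleaves the three benzyl ethers and, through the benzylic alcohol, reduces the aryl ketone para to the aryloxy donor to CH2 in acidic medium.

Step 20
Reactants: 30 macrocyclic 2-methoxyhydroquinone with free ring C phenol
Product: 31 target quinone
Conditions: Ag2O, Na2SO4, Et2O–acetone, rt
Reagents that add atoms: none
Why: Two-electron oxidation of the para-hydroquinone to the quinone; the ring C phenol has no ortho or para hydroxyl partner and should resist this mild oxidant.

## Compound list

1 | 2-methoxyhydroquinone | COc1cc(O)ccc1O | starting material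
2 | 1,4-bis(benzyloxy)-2-methoxybenzene | COc1cc(OCc2ccccc2)ccc1OCc1ccccc1 | intermediate
3 | 2,5-bis(benzyloxy)-4-methoxybenzaldehyde | COc1cc(OCc2ccccc2)c(C=O)cc1OCc1ccccc1 | intermediate
4 | 2,5-bis(benzyloxy)-4-methoxyphenyl formate | COc1cc(OCc2ccccc2)c(OC=O)cc1OCc1ccccc1 | intermediate
5 | 2,5-bis(benzyloxy)-4-methoxyphenol | COc1cc(OCc2ccccc2)c(O)cc1OCc1ccccc1 | intermediate
6 | allyl bromide | C=CCBr | starting material
7 | 1,4-bis(benzyloxy)-2-methoxy-5-(prop-2-en-1-yloxy)benzene | COc1cc(OCc2ccccc2)c(OCC=C)cc1OCc1ccccc1 | intermediate
8 | 3,6-bis(benzyloxy)-4-methoxy-2-(prop-2-en-1-yl)phenol | COc1cc(OCc2ccccc2)c(O)c(CC=C)c1OCc1ccccc1 | intermediate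
9 | 1-bromo-3-iodobenzene | Brc1cccc(I)c1 | starting material
10 | 1,4-bis(benzyloxy)-2-(3-bromophenoxy)-5-methoxy-3-(prop-2-en-1-yl)benzene | COc1cc(OCc2ccccc2)c(Oc2cccc(Br)c2)c(CC=C)c1OCc1ccccc1 | intermediate
11 | 2-[2,5-bis(benzyloxy)-6-(3-bromophenoxy)-3-methoxyphenyl]acetaldehyde | COc1cc(OCc2ccccc2)c(Oc2cccc(Br)c2)c(CC=O)c1OCc1ccccc1 | intermediate
12 | 2-[2,5-bis(benzyloxy)-6-(3-bromophenoxy)-3-methoxyphenyl]ethan-1-ol | COc1cc(OCc2ccccc2)c(Oc2cccc(Br)c2)c(CCO)c1OCc1ccccc1 | intermediate
13 | potassium vinyltrifluoroborate | C=C[B-](F)(F)F.[K+] | starting material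
14 | 2-[2,5-bis(benzyloxy)-6-(3-ethenylphenoxy)-3-methoxyphenyl]ethan-1-ol | COc1cc(OCc2ccccc2)c(Oc2cccc(C=C)c2)c(CCO)c1OCc1ccccc1 | intermediate
15 | 5-bromo-2-hydroxybenzaldehyde | O=Cc1cc(Br)ccc1O | starting material
16 | 2-(benzyloxy)-5-bromobenzaldehyde | O=Cc1cc(Br)ccc1OCc1ccccc1 | intermediate
17 | 2-(benzyloxy)-5-bromophenyl formate | O=COc1cc(Br)ccc1OCc1ccccc1 | intermediate
18 | 2-(benzyloxy)-5-bromophenol | Oc1cc(Br)ccc1OCc1ccccc1 | intermediate
19 | acryloyl chloride | C=CC(=O)Cl | starting material
20 | 2-(benzyloxy)-5-bromophenyl prop-2-enoate | C=CC(=O)Oc1cc(Br)ccc1OCc1ccccc1 | intermediate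
21 | 1-(benzyloxy)-4-bromo-2-(buta-1,3-dien-2-yloxy)benzene | C=CC(=C)Oc1cc(Br)ccc1OCc1ccccc1 | intermediate
22 | B-alkyl-9-BBN borane of 14, hydroxyl held as its 9-BBN borinate | COc1cc(OCc2ccccc2)c(Oc2cccc(CCB3C4CCCC3CCC4)c2)c(CCOB2C3CCCC2CCC3)c1OCc1ccccc1 | intermediate
23 | 2-[2,5-bis(benzyloxy)-6-(3-{2-[4-(benzyloxy)-3-(buta-1,3-dien-2-yloxy)phenyl]ethyl}phenoxy)-3-methoxyphenyl]ethan-1-ol | COc1cc(OCc2ccccc2)c(Oc2cccc(CCc3ccc(OCc4ccccc4)c(OC(=C)C=C)c3)c2)c(CCO)c1OCc1ccccc1 | intermediate
24 | corresponding arylacetaldehyde | COc1cc(OCc2ccccc2)c(Oc2cccc(CCc3ccc(OCc4ccccc4)c(OC(=C)C=C)c3)c2)c(CC=O)c1OCc1ccccc1 | intermediate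
25 | ethynylmagnesium bromide | C#C[Mg]Br | starting material
26 | corresponding 1-arylbut-3-yn-2-ol, racemic | COc1cc(OCc2ccccc2)c(Oc2cccc(CCc3ccc(OCc4ccccc4)c(OC(=C)C=C)c3)c2)c(CC(O)C#C)c1OCc1ccccc1 | intermediate
27 | corresponding 1-arylbut-3-yn-2-one (seco dienyl ether–ynone) | COc1cc(OCc2ccccc2)c(Oc2cccc(CCc3ccc(OCc4ccccc4)c(OC(=C)C=C)c3)c2)c(CC(=O)C#C)c1OCc1ccccc1 | intermediate
28 | macrocyclic cyclohexa-1,4-dienyl ketone | COc1cc(OCc2ccccc2)c2c(CC(=O)C3=CCC(=CC3)Oc3cc(ccc3OCc3ccccc3)CCc3cccc(c3)O2)c1OCc1ccccc1 | intermediate
29 | macrocyclic aryl ketone, tribenzyl ether | COc1cc(OCc2ccccc2)c2c(CC(=O)c3ccc(cc3)Oc3cc(ccc3OCc3ccccc3)CCc3cccc(c3)O2)c1OCc1ccccc1 | intermediate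
30 | macrocyclic 2-methoxyhydroquinone with free ring C phenol | COc1cc(O)c2c(CCc3ccc(cc3)Oc3cc(ccc3O)CCc3cccc(c3)O2)c1O | intermediate
31 | target quinone CNP0332646.0 | COC1=CC(=O)C2=C(CCc3ccc(cc3)Oc3cc(ccc3O)CCc3cccc(c3)O2)C1=O | target

## Step count and least certain steps

Total: 20 steps. Longest linear sequence: 16 steps (steps 1–8, then 13–20). The ring C branch (steps 9–12) joins at step 13.

**Step 17 (key step).** The most likely failure is oligomerisation by cycloaddition between molecules, because the entropic cost of bringing the two ends of a 14-atom tether together may exceed what dilution can compensate. A second risk is erosion of the para preference if the tether forces the meta-bridged transition state. Thermal isomerisation of the ynone through its acidic benzylic CH2 is also possible.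

The fallback separates ring formation from ring closure and uses known reaction types; it sets out from 14 and 21 and rejoins the route at 30.
- Alcohol 14 is oxidised with buffered Dess–Martin periodinane to the styrene-bearing arylacetaldehyde F1.
- HC≡CMgBr converts it to the racemic propargylic alcohol F2, and a second Dess–Martin oxidation gives the styrene-bearing ynone F3.
- F3 and an excess of diene 21 are heated at high concentration in toluene. The Diels–Alder reaction between two molecules should give the para-substituted cyclohexa-1,4-diene adduct F4.
- DDQ aromatises it to the open-chain aryl ketone F5, which carries the ring D vinyl group and the ring C bromide.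
- An intramolecular Heck reaction at high dilution (Pd(OAc)2, tri-o-tolylphosphine, Et3N, DMF, 90 °C) closes the macrocyclic (E)-stilbene ketone F6.
- The hydrogenation conditions of step 19 then reduce the stilbene, the ketone and the benzyl ethers together to give 30.

**Step 13.** The diene may be lost through hydroboration by residual B–H or through addition of a palladium hydride, and the electron-rich bromide may undergo slow oxidative addition at 40 °C.

The fallback couples first and builds the diene afterwards; it sets out from 14 and 18 and rejoins at 23.
- Alcohol 14 is silylated (TBSCl, imidazole) to the silyl ether F7.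
- Hydroboration with 9-BBN gives the B-alkyl-9-BBN borane F8 (not isolated).
- Coupling with the free bromophenol 18 (Pd(dppf)Cl2, aq K3PO4, DMF–THF, 60 °C) gives the bibenzyl phenol F9.
- Acryloyl chloride and Et3N give the aryl acrylate F10. Cp2TiMe2 then methylenates it, with no other carbonyl present, to the silyl-protected dienyl ether F11.
- TBAF removes the silyl group to give 23.

**Step 12.** Radical polymerisation of the acrylate or of the product diene at 65 °C, and hydrolysis of the enol ether during isolation, are the likely losses.

The fallback avoids carbonyl methylenation; it sets out from 18 and rejoins at 21.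
- Phenol 18 is added to 2-vinyloxirane with Pd2(dba)3 and the racemic trans-1,2-diaminocyclohexane bis(2-diphenylphosphinobenzamide) ligand (CH2Cl2, rt). Attack at the internal allyl terminus should give the racemic 2-aryloxybut-3-en-1-ol F12.
- Mesylation (MsCl, Et3N) gives the mesylate F13.
- KOt-Bu in THF at 0 °C removes the allylic proton alpha to oxygen in an E2 elimination to give diene 21.

**Step 19.** Reduction may stall at the benzylic alcohol, and the free hydroquinone may decompose oxidatively on prolonged exposure.

The fallback removes the ketone oxygen by ionic reduction before debenzylation; it sets out from 29 and rejoins at 30.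
- NaBH4 (THF–MeOH) gives the macrocyclic benzylic alcohol F14.
- Et3SiH with trifluoroacetic acid (CH2Cl2, 0 °C) reduces the para-aryloxy-stabilised benzylic cation to the macrocyclic tribenzyl ether F15.
- Neutral hydrogenolysis (H2, Pd/C, EtOAc) then gives 30.

**Step 6.** Incomplete conversion of the hindered phenoxide, a second coupling at the C–Br bond and base-induced migration of the allyl double bond are the risks.

The fallback is a metal-free arylation; it sets out from 8 and rejoins at 10 with no new intermediate. Phenol 8 is deprotonated with KOt-Bu in THF and treated at rt with (3-bromophenyl)(2,4,6-trimethoxyphenyl)iodonium tosylate. This hypervalent-iodine reagent transfers the 3-bromophenyl group to hindered phenoxides by ligand coupling.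

Further compounds

F1 | step 17 | 2-[2,5-bis(benzyloxy)-6-(3-ethenylphenoxy)-3-methoxyphenyl]acetaldehyde | COc1cc(OCc2ccccc2)c(Oc2cccc(C=C)c2)c(CC=O)c1OCc1ccccc1
F2 | step 17 | racemic 1-[2,5-bis(benzyloxy)-6-(3-ethenylphenoxy)-3-methoxyphenyl]but-3-yn-2-ol | COc1cc(OCc2ccccc2)c(Oc2cccc(C=C)c2)c(CC(O)C#C)c1OCc1ccccc1
F3 | step 17 | 1-[2,5-bis(benzyloxy)-6-(3-ethenylphenoxy)-3-methoxyphenyl]but-3-yn-2-one | COc1cc(OCc2ccccc2)c(Oc2cccc(C=C)c2)c(CC(=O)C#C)c1OCc1ccccc1
F4 | step 17 | open-chain cyclohexa-1,4-dienyl ketone from F3 and 21 | COc1cc(OCc2ccccc2)c(Oc2cccc(C=C)c2)c(CC(=O)C2=CCC(=CC2)Oc2cc(Br)ccc2OCc2ccccc2)c1OCc1ccccc1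
F5 | step 17 | open-chain aryl ketone with ring D vinyl group and ring C bromide | COc1cc(OCc2ccccc2)c(Oc2cccc(C=C)c2)c(CC(=O)c2ccc(cc2)Oc2cc(Br)ccc2OCc2ccccc2)c1OCc1ccccc1
F6 | step 17 | macrocyclic (E)-stilbene ketone, tribenzyl ether | COc1cc(OCc2ccccc2)c2c(CC(=O)c3ccc(cc3)Oc3cc(ccc3OCc3ccccc3)/C=C/c3cccc(c3)O2)c1OCc1ccccc1
F7 | step 13 | tert-butyldimethylsilyl ether of 14 | COc1cc(OCc2ccccc2)c(Oc2cccc(C=C)c2)c(CCO[Si](C)(C)C(C)(C)C)c1OCc1ccccc1
F8 | step 13 | B-alkyl-9-BBN borane of F7 | COc1cc(OCc2ccccc2)c(Oc2cccc(CCB3C4CCCC3CCC4)c2)c(CCO[Si](C)(C)C(C)(C)C)c1OCc1ccccc1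
F9 | step 13 | bibenzyl with free ring C phenol and silyl-protected hydroxyethyl chain | COc1cc(OCc2ccccc2)c(Oc2cccc(CCc3ccc(OCc4ccccc4)c(O)c3)c2)c(CCO[Si](C)(C)C(C)(C)C)c1OCc1ccccc1
F10 | step 13 | aryl acrylate of F9 | COc1cc(OCc2ccccc2)c(Oc2cccc(CCc3ccc(OCc4ccccc4)c(OC(=O)C=C)c3)c2)c(CCO[Si](C)(C)C(C)(C)C)c1OCc1ccccc1
F11 | step 13 | tert-butyldimethylsilyl ether of 23 | COc1cc(OCc2ccccc2)c(Oc2cccc(CCc3ccc(OCc4ccccc4)c(OC(=C)C=C)c3)c2)c(CCO[Si](C)(C)C(C)(C)C)c1OCc1ccccc1
F12 | step 12 | racemic 2-[2-(benzyloxy)-5-bromophenoxy]but-3-en-1-ol | OCC(C=C)Oc1cc(Br)ccc1OCc1ccccc1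
F13 | step 12 | racemic 2-[2-(benzyloxy)-5-bromophenoxy]but-3-en-1-yl methanesulfonate | CS(=O)(=O)OCC(C=C)Oc1cc(Br)ccc1OCc1ccccc1
F14 | step 19 | macrocyclic benzylic alcohol, tribenzyl ether, racemic | COc1cc(OCc2ccccc2)c2c(CC(O)c3ccc(cc3)Oc3cc(ccc3OCc3ccccc3)CCc3cccc(c3)O2)c1OCc1ccccc1
F15 | step 19 | macrocyclic tribenzyl ether with both ethylene bridges | COc1cc(OCc2ccccc2)c2c(CCc3ccc(cc3)Oc3cc(ccc3OCc3ccccc3)CCc3cccc(c3)O2)c1OCc1ccccc1
F0 | step 6 | none | none
A1 | alternative 1 | ring C tert-butyldimethylsilyl ether of the target quinone | COC1=CC(=O)C2=C(CCc3ccc(cc3)Oc3cc(ccc3O[Si](C)(C)C(C)(C)C)CCc3cccc(c3)O2)C1=O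
A2 | alternative 1 | macrocyclic 4-hydroxy-4-(methoxyethynyl)cyclobutenone, racemic | COC#CC1(O)C(=O)C2=C1Oc1cccc(c1)CCc1ccc(O[Si](C)(C)C(C)(C)C)c(c1)Oc1ccc(CC2)cc1
A3 | alternative 2 | ring C methoxymethyl ether of the target quinone | COC1=CC(=O)C2=C(CCc3ccc(cc3)Oc3cc(ccc3OCOC)CCc3cccc(c3)O2)C1=O
A4 | alternative 2 | seco 2-bromo-3-alkyl-5-methoxy-1,4-benzoquinone with free ring D phenol | COC1=CC(=O)C(Br)=C(CCc2ccc(cc2)Oc2cc(ccc2OCOC)CCc2cccc(O)c2)C1=O
A5 | alternative 3 | macrocycle with free ring C phenol, one ortho bromine and ring A as dibenzyl hydroquinone ether | COc1cc(OCc2ccccc2)c2c(CCc3ccc(cc3)Oc3cc(cc(Br)c3O)CCc3cccc(c3)O2)c1OCc1ccccc1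
A6 | alternative 3 | seco bisphenol with ring C as 2,6-dibromo-4-alkylphenol and ring B as 4-alkylphenol | COc1cc(OCc2ccccc2)c(Oc2cccc(CCc3cc(Br)c(O)c(Br)c3)c2)c(CCc2ccc(O)cc2)c1OCc1ccccc1
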